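**Plan**

- Retrosynthesis: the thioacetate S–C10' bond is cut first, leaving a primary alcohol carried as a silyl ether. A C1'=C2' alkene is then reinstated on the chain. The pyrone ring is cut at C4–C5 and O1–C6 into a three-carbon acid and a thirteen-carbon enyne. The enyne is cut at its alkyne–alkene single bond; the acid is cut at its formyl C–C bond and its enol O–CH3 bond.
- Enabling feature: in the pyrone ring O1–C2(=O)–C3(OMe)=C4(OMe)–C5(Me)=C6(chain), the atoms C2, C3 and C4 with both methoxy groups are a 2,3-dimethoxyacrylic acid whose C4–H lies cis to the carboxyl group. C5(Me)=C6 is a masked propynyl unit, and an alkenyl group on C6 decides which alkyne carbon bonds to C4.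
- Forward order: the acid arm (steps 1–2) and the enyne arm (steps 3–5) are made separately. Step 6 joins them and closes the only ring, the pyrone. Steps 7–9 saturate the chain, free the alcohol and install the thioacetate.
- Stereochemistry: the target has no stereocentre. Two alkene geometries matter on the way: Z in the acid (thermodynamic enol ether geometry) and E in the enyne (syn-hydrozirconation). The side-chain alkene is erased in step 7.

Key step: step 6

Remark: enol ether formation in step 1 is assumed to favour the Z isomer, since β-methoxyacrylates generally settle with the methoxy group trans to the ester; if an E/Z mixture forms, it would be separated or equilibrated with acid before step 2.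

**Route**

Step 1
Reactants: 1 methyl methoxyacetate; 2 methyl formate
Product: 4 methyl (Z)-2,3-dimethoxyacrylate, via sodium enolate of methyl 2-methoxy-3-oxopropanoate 3 (not isolated)
Conditions: NaH (1.1 equiv), HCO2Me (3 equiv), THF, 0 °C to rt; volatiles removed; then Me2SO4 (1.3 equiv), DMF, rt
Reagents that add atoms: dimethyl sulfate, COS(=O)(=O)OC
Why: Crossed Claisen formylation of the ester enolate by non-enolisable methyl formate is driven by formation of the stabilised sodium enolate, and the hard electrophile Me2SO4 in DMF alkylates that enolate on oxygen to give the enol ether with its methoxy group trans to the ester (Z).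

Step 2
Reactants: 4 methyl (Z)-2,3-dimethoxyacrylate
Product: 6 (Z)-2,3-dimethoxyacrylic acid, via sodium (Z)-2,3-dimethoxyacrylate 5 (not isolated)
Conditions: NaOH (1.5 equiv), MeOH/H2O, rt; then 1 M HCl to pH 3, 0 °C, immediate extraction into EtOAc
Reagents that add atoms: sodium hydroxide, [Na+].[OH-]
Why: Ester saponification by acyl–oxygen cleavage; the β-methoxyacrylate is a vinylogous carbonate that tolerates aqueous base at room temperature, and brief cold acidification should release the acid without hydrolysing the enol ether or changing its geometry.

Step 3
Reactants: 7 dec-9-yn-1-ol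
Product: 8 tert-butyl(dec-9-yn-1-yloxy)dimethylsilane
Conditions: TBSCl (1.1 equiv), imidazole (2 equiv), CH2Cl2, 0 °C to rt
Reagents that add atoms: tert-butyldimethylsilyl chloride, CC(C)(C)[Si](C)(C)Cl
Why: Imidazole-promoted silylation of a primary alcohol; the terminal alkyne is inert and the silyl ether shields the hydroxyl from the zirconium hydride, the silver oxidant and the later metal catalysts.

Step 4
Reactants: 8 tert-butyl(dec-9-yn-1-yloxy)dimethylsilane
Product: 10 (E)-tert-butyl[(10-iododec-9-en-1-yl)oxy]dimethylsilane, via (E)-alkenylzirconocene chloride 9 (not isolated)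
Conditions: Cp2Zr(H)Cl (1.3 equiv), THF, rt, dark; then I2 (1.2 equiv), THF, 0 °C
Reagents that add atoms: iodine, [I][I]
Why: Hydrozirconation of a terminal alkyne is a syn addition that places zirconium on the terminal carbon, and iodinolysis of the C–Zr bond proceeds with retention, so the (E)-1-iodoalkene should result.

Step 5
Reactants: 10 (E)-tert-butyl[(10-iododec-9-en-1-yl)oxy]dimethylsilane; 11 propyne
Product: 12 (E)-tert-butyldimethyl(tridec-9-en-11-yn-1-yloxy)silane
Conditions: propyne (about 1 M in THF, 3 equiv), PdCl2(PPh3)2 (3 mol%), CuI (6 mol%), Et3N, THF, rt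
Reagents that add atoms: none
Why: Sonogashira coupling: oxidative addition of the vinyl iodide to zerovalent palladium, transmetallation from the copper acetylide of propyne and reductive elimination occur at room temperature with retention of the E geometry.

Step 6
Reactants: 6 (Z)-2,3-dimethoxyacrylic acid (1.3 equiv); 12 (E)-tert-butyldimethyl(tridec-9-en-11-yn-1-yloxy)silane
Product: 13 6-[(E)-10-(tert-butyldimethylsilyloxy)dec-1-en-1-yl]-3,4-dimethoxy-5-methyl-2H-pyran-2-one
Conditions: [Cp*RhCl2]2 (2.5 mol%), Ag2CO3 (1.0 equiv), DMF, 100 °C, N2
Reagents that add atoms: none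
Why: The carboxylate of 6 binds Cp*-ligated trivalent rhodium and directs concerted metallation–deprotonation to the cis C4–H, giving a five-membered rhodacycle; the alkyne of 12 inserts into the Rh–C bond to give a seven-membered rhodacycle, and C–O reductive elimination releases the lactone and monovalent rhodium, which Ag2CO3 returns to the trivalent state. The closest known reaction type is the rhodium-catalysed oxidative annulation of substituted acrylic acids with internal alkynes to 2-pyrones, combined with the established use of 1,3-enynes as regiodirecting alkynes in Cp*Rh annulations. The pyrone ring closes by an intermolecular oxidative [4+2] annulation: C4–C5 forms by migratory insertion and O1–C6 by reductive elimination from the seven-membered metallacycle. No stereocentre is created. The step needs regioselective insertion, which the enyne secures: rhodium prefers the alkyne carbon bearing the alkenyl group, so the methyl-bearing carbon becomes C5 and the alkenyl-bearing carbon becomes C6 on O1. The E geometry of 12 leaves no allylic C–H cis to the alkyne, which closes off a 1,4-rhodium shift, and the Z geometry of 6 presents its only vinylic C–H cis to the carboxyl group.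

Step 7
Reactants: 13 6-[(E)-10-(tert-butyldimethylsilyloxy)dec-1-en-1-yl]-3,4-dimethoxy-5-methyl-2H-pyran-2-one
Product: 14 6-[10-(tert-butyldimethylsilyloxy)decyl]-3,4-dimethoxy-5-methyl-2H-pyran-2-one
Conditions: H2 (1 atm), 10% Pd/C, EtOAc, rt, stopped after one equivalent of uptake
Reagents that add atoms: none
Why: Heterogeneous catalytic hydrogenation should saturate the unhindered disubstituted side-chain alkene much faster than the two tetrasubstituted, donor-substituted ring double bonds of the 2-pyrone, and the aprotic solvent keeps the silyl ether intact; the step precedes sulfur introduction so that the catalyst is not poisoned.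

Step 8
Reactants: 14 6-[10-(tert-butyldimethylsilyloxy)decyl]-3,4-dimethoxy-5-methyl-2H-pyran-2-one
Product: 15 6-(10-hydroxydecyl)-3,4-dimethoxy-5-methyl-2H-pyran-2-one
Conditions: HF·pyridine, pyridine, THF, 0 °C to rt
Reagents that add atoms: none
Why: Fluoride-mediated desilylation driven by the strong Si–F bond; buffered HF·pyridine is non-basic, so the lactone and the ring methoxy groups should not be attacked.

Step 9
Reactants: 15 6-(10-hydroxydecyl)-3,4-dimethoxy-5-methyl-2H-pyran-2-one
Product: 16 lehualide H, S-[10-(4,5-dimethoxy-3-methyl-6-oxo-6H-pyran-2-yl)decyl] ethanethioate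
Conditions: PPh3 (1.5 equiv), DIAD (1.5 equiv), THF, 0 °C; then AcSH (1.5 equiv), 0 °C to rt
Reagents that add atoms: thioacetic acid, CC(=O)S
Why: Mitsunobu thioesterification: the primary alcohol is activated as its alkoxyphosphonium salt and displaced in an SN2 step by thioacetate, thioacetic acid being acidic enough to protonate the betaine.

**Compound list**

1 | methyl methoxyacetate | COCC(=O)OC | starting material
2 | methyl formate | COC=O | starting material
3 | sodium enolate of methyl 2-methoxy-3-oxopropanoate (enolate geometry not fixed; formed in the flask, not isolated) | [Na+].[O-]C=C(OC)C(=O)OC | intermediate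
4 | methyl (Z)-2,3-dimethoxyacrylate | CO/C=C(\OC)C(=O)OC | intermediate
5 | sodium (Z)-2,3-dimethoxyacrylate (formed in the flask, not isolated) | CO/C=C(\OC)C(=O)[O-].[Na+] | intermediate
6 | (Z)-2,3-dimethoxyacrylic acid | CO/C=C(\OC)C(=O)O | intermediate
7 | dec-9-yn-1-ol | C#CCCCCCCCCO | starting material
8 | tert-butyl(dec-9-yn-1-yloxy)dimethylsilane | C#CCCCCCCCCO[Si](C)(C)C(C)(C)C | intermediate
9 | (E)-[10-(tert-butyldimethylsilyloxy)dec-1-en-1-yl]zirconocene chloride (formed in the flask, not isolated) | Cl[Zr](/C=C/CCCCCCCCO[Si](C)(C)C(C)(C)C)(C1C=CC=C1)C1C=CC=C1 | intermediate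
10 | (E)-tert-butyl[(10-iododec-9-en-1-yl)oxy]dimethylsilane | I/C=C/CCCCCCCCO[Si](C)(C)C(C)(C)C | intermediate
11 | propyne | CC#C | starting material
12 | (E)-tert-butyldimethyl(tridec-9-en-11-yn-1-yloxy)silane | CC#C/C=C/CCCCCCCCO[Si](C)(C)C(C)(C)C | intermediate
13 | 6-[(E)-10-(tert-butyldimethylsilyloxy)dec-1-en-1-yl]-3,4-dimethoxy-5-methyl-2H-pyran-2-one | COc1c(C)c(/C=C/CCCCCCCCO[Si](C)(C)C(C)(C)C)oc(=O)c1OC | intermediate
14 | 6-[10-(tert-butyldimethylsilyloxy)decyl]-3,4-dimethoxy-5-methyl-2H-pyran-2-one | COc1c(C)c(CCCCCCCCCCO[Si](C)(C)C(C)(C)C)oc(=O)c1OC | intermediate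
15 | 6-(10-hydroxydecyl)-3,4-dimethoxy-5-methyl-2H-pyran-2-one | COc1c(C)c(CCCCCCCCCCO)oc(=O)c1OC | intermediate
16 | lehualide H | COc1c(C)c(CCCCCCCCCCSC(C)=O)oc(=O)c1OC | target

**Count and risks**

Total step count: 9. Longest linear sequence: 7 steps (steps 3 to 9, from dec-9-yn-1-ol); the acid arm adds 2 steps in parallel.

Risk 1, step 6. The enyne may insert with the wrong orientation, the acid may lose CO2 under silver at high temperature before metallation, or metallation at the methoxy-bearing carbon may be slow. The fallback gives up C–H activation for a classical acylation–lactonisation assembly of the pyrone and sets out from 1.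
- Crossed Claisen acylation of the lithium enolate of 1 (LiHMDS, THF, −78 °C) with propanoyl chloride would give methyl 2-methoxy-3-oxopentanoate F1.
- After double deprotonation (NaH, then n-BuLi, THF, 0 °C), F1 would be acylated at its ethyl CH2 group by commercial methyl undec-10-enoate to give methyl 2-methoxy-4-methyl-3,5-dioxopentadec-14-enoate F2.
- DBU in hot toluene would lactonise this to 6-(dec-9-en-1-yl)-4-hydroxy-3-methoxy-5-methyl-2H-pyran-2-one F3.
- Me2SO4 and K2CO3 in acetone would methylate the 4-hydroxyl to give 6-(dec-9-en-1-yl)-3,4-dimethoxy-5-methyl-2H-pyran-2-one F4.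
- Radical anti-Markovnikov addition of thioacetic acid to the terminal alkene (AIBN, toluene, 80 °C) would come back to the route at 16.

Risk 2, step 1. C-methylation may compete with O-methylation, and kinetic alkylation may give an E/Z mixture of enol ethers. The fallback replaces enolate alkylation by acetal formation and thermodynamic elimination and sets out from 1 and 2.
- Formylation as in step 1, followed by acidic work-up, would give methyl 2-methoxy-3-oxopropanoate F5.
- HC(OMe)3 in MeOH with catalytic H2SO4 would convert it into methyl 2,3,3-trimethoxypropanoate F6.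
- Acid-catalysed thermal loss of methanol (catalytic TsOH, about 150 °C, methanol distilled off) would come back to the route at 4 as the more stable Z isomer.

Risk 3, step 7. The palladium surface may over-reduce the ring double bonds of the pyrone or cleave the silyl ether. The fallback sets out from 13 and replaces surface hydrogenation by a metal-free concerted hydrogen transfer from diimide, generated in the flask from 2-nitrobenzenesulfonyl hydrazide and Et3N in CH2Cl2 at room temperature. Diimide reduces only unpolarised, unhindered C=C bonds and leaves tetrasubstituted enol ether double bonds and silyl ethers alone. It would come back to the route at 14 and makes no compound outside the list (F0).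

**Further compounds**

F1 | step 6 | methyl 2-methoxy-3-oxopentanoate (racemic) | CCC(=O)C(OC)C(=O)OC
F2 | step 6 | methyl 2-methoxy-4-methyl-3,5-dioxopentadec-14-enoate (mixture of diastereomers and enol forms) | C=CCCCCCCCCC(=O)C(C)C(=O)C(OC)C(=O)OC
F3 | step 6 | 6-(dec-9-en-1-yl)-4-hydroxy-3-methoxy-5-methyl-2H-pyran-2-one | C=CCCCCCCCCc1oc(=O)c(OC)c(O)c1C
F4 | step 6 | 6-(dec-9-en-1-yl)-3,4-dimethoxy-5-methyl-2H-pyran-2-one | C=CCCCCCCCCc1oc(=O)c(OC)c(OC)c1C
F5 | step 1 | methyl 2-methoxy-3-oxopropanoate (racemic, in equilibrium with its enol) | COC(C=O)C(=O)OC
F6 | step 1 | methyl 2,3,3-trimethoxypropanoate (racemic) | COC(OC)C(OC)C(=O)OC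
F0 | step 7 | none | none
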